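## The problem

Catechin 5,4'-di-O-gallate (22) is a flavan-3-ol. Rings A and C form a chroman, the catechol ring B sits on C2, a hydroxyl sits on C3, and galloyl esters occupy O5 of ring A and O4' of ring B, while O7, O3' and O3 remain free. The only stereocentres are the adjacent C2 (R) and C3 (S), trans to each other. Because they are neighbours, either could in principle direct the other, but it is simplest to set both in a single syn addition across a C2=C3 double bond: the mechanism then fixes the relative configuration and only the absolute sense must come from a reagent. Two specific phenols must be acylated and three phenols plus the secondary alcohol must not, so the three equivalent oxygens of a phloroglucinol-type ring A have to be told apart, as do the two catechol oxygens of ring B. The aryl gallates are the fragile part: base and nucleophiles cleave or transesterify them, the O4' ester can migrate to a free O3', and the free polyphenol oxidises in air. The esters must therefore go on late and the last step must be neutral. The benzylic C2–O1 bond tolerates neither strong acid (ring opening, epimerisation at C2) nor forcing hydrogenolysis. The feature that makes the key step possible is that, at the alkene oxidation level, C2 (bearing O1 and ring B) is the carbonyl carbon of a ring-B benzoate on the ring-A oxygen that becomes O1, and C3 is the carbonyl carbon of an arylacetaldehyde whose CH2 (C4) hangs on C4a. The two carbonyls sit on ortho positions of ring A, placed for reductive closure of ring C.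

## Retrosynthesis

**22 ⇒ 21 ⇒ 19 + 20.** The target is cut first at the two acyl–oxygen bonds O5–C(=O) and O4'–C(=O). The nona-benzyl ether 21 should give 22 in one neutral hydrogenolysis. 21 is the double ester of diphenol 19 with two molecules of 3,4,5-tris(benzyloxy)benzoic acid 20. Acylating last keeps the sensitive aryl gallates out of every basic, acidic or reducing step. Acylating earlier would also put two extra aryl esters next to the titanium chemistry, where they could compete with the benzoate. The forward reaction has to esterify two phenols completely and nothing else.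

**19 ⇒ 18 ⇒ 17.** Diphenol 19 carries benzyl on O7, O3' and O3 and nothing on O5 and O4'. It comes from 18 by removing two methoxymethyl (MOM) ethers, and 18 comes from alcohol 17 by benzylating O3. This two-tier protection is the bookkeeping of the whole route: MOM marks the two oxygens that will be galloylated, benzyl marks those that are freed at the end. Benzylating O3 costs one step but removes any competition between the secondary alcohol and the phenols in the esterification.

**17 ⇒ 15.** The C3–O and C2–H bonds are cut together, leading to the flav-2-ene (2-aryl-4H-chromene) 15. Hydroboration of an enol ether puts boron on the carbon β to oxygen (C3) and hydrogen on C2 from the same face, so ring B and the future hydroxyl end up trans, as required. A pinene-derived chiral monoalkylborane is asked to choose the face. Both stereocentres are thus created in one step from a flat, achiral precursor.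

**15 ⇒ 14 (key disconnection).** The C2=C3 double bond is cut into the two carbonyl groups of aldehyde-ester 14. Against the neighbouring cuts this one has clear advantages. Closing O1–C2 needs a stereodefined acyclic diol or epoxide and risks ionisation at the electron-rich benzylic carbon. Closing C4–C4a by electrophilic substitution has no regiocontrol on ring A. The C2=C3 cut divides the molecule into a ring-A phenol and a ring-B benzoic acid joined by an ordinary ester, and the ester oxygen becomes O1, so the oxygen pattern of ring A is settled before the ring is made. The forward reaction, a reductive aldehyde–ester coupling with low-valent titanium, must favour the intramolecular cross-coupling over dimerisation of the aldehyde.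

**14 ⇒ 12 ⇒ 11 ⇒ 10 + 4.** The aldehyde of 14 is traced to the allyl group of 12 (oxidative cleavage through diol 13), so the sensitive arylacetaldehyde exists only immediately before the key step. The MOM ether on O5 of 12 comes from phenol 11. The ester bond of 11 is cut to give the symmetric diphenol 10 and acid 4. Since the two hydroxyls of 10 are equivalent, whichever is acylated becomes O1 and the other becomes O5. The only demand on the forward step is mono-acylation.

**10 ⇒ 9 ⇒ 7 ⇒ 6 ⇒ 5.** The aryl–allyl bond (the future C4a–C4 bond) is cut. The carbon between two MOM ethers of 7 is the most readily lithiated position, so aryllithium 8 should form there and nowhere else, and its allylation gives 9. Acid removes both MOM groups to give 10. 7 is the bis-MOM ether of 5-(benzyloxy)resorcinol 6, the mono-benzyl ether of phloroglucinol 5. The benzyl group placed first becomes the O7 protecting group.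

**4 ⇒ 3 ⇒ 2 ⇒ 1.** Acid 4 comes from methyl ester 3 by saponification, 3 from phenol 2 by benzylation, and 2 from methyl 3,4-dihydroxybenzoate 1 by MOM protection of the more acidic 4-OH. This order places MOM on the oxygen that becomes O4' and benzyl on the one that becomes O3'.

## Roads not taken

**Alternative 1:** The cut goes through ring A itself (C4a–C8a, C5–C6 and C8–C8a). Forward, irradiation of diazo ketone A2 causes a Wolff rearrangement to vinylketene A3, which adds to siloxyalkyne A4. A [2+2] cycloaddition, four-electron ring opening and six-electron closure (a Danheiser-type benzannulation) deliver phenol A1, with O1 free, O5 silylated, O7 benzylated and the diol stereocentres already in place.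
- Merit: the three ring-A oxygens emerge fully differentiated without any statistical protection. In this respect the road is better than the chosen plan, which desymmetrises phloroglucinol 5 twice by statistical reactions.
- Weak points: a benzene ring that can be bought is rebuilt from two acyclic partners, each needing several steps, and A2 is an enol-ether diazo ketone of doubtful stability. The photochemical step is awkward to scale. Ring C must still be closed afterwards by displacement at the benzylic carbon, where the electron-rich ring B invites ionisation and erosion of configuration.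
- Comparison: against the cleaner oxygen differentiation the chosen plan sets a far shorter access to its cyclisation substrate and a ring closure that creates no stereocentre.

**Alternative 2:** The cut removes O1–C8a and C4–C4a, so ring C is annulated onto an aryne. Forward, a fluoride source releases aryne A7 from silylaryl triflate A6. The benzylic alkoxide of the anti aldol ester A8 adds to the aryne carbon remote from the methoxymethoxy group, and the aryl anion formed at C4a attacks the methyl ester to give the protected trans-dihydroflavonol A5.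
- Merits: the plan is convergent, the regiochemistry of addition to a 3-alkoxyaryne is predictable, and both stereocentres come from an auxiliary-controlled glycolate aldol reaction. That is a firmer source of absolute configuration than the reagent-controlled hydroboration of the chosen plan.
- Weak points: a β-alkoxide of an aldol adduct under basic fluoride conditions can fragment by retro-aldol reaction. The product is a 3-alkoxy-4-ketone whose C2 centre can be lost by base-induced opening of ring C. The C4 carbonyl is not wanted and costs two further steps (reduction, benzylic deoxygenation). A6 needs a differentiated phloroglucinol as well, plus silyl and triflate groups, so the ring-A problem is not eased.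
- Comparison: the chosen plan reaches the C4 methylene directly and closes ring C without a stereocentre at risk. It concedes the more secure stereochemical footing of the aldol.

**Alternative 3:** The cut is O1–C2, with C2 as an epoxide carbon. Forward, a fluoride source removes the two silyl ethers of trans epoxide A10. Either of the two equivalent ring-A phenoxides attacks the benzylic epoxide carbon with inversion, closing ring C and giving A9 with the (2R,3S) configuration and free 3-OH and 5-OH. A10 would come from catalytic asymmetric epoxidation of the trans alkene A11.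
- Merits: this is probably the shortest road. The symmetry of ring A is used, so no desymmetrisation is needed before cyclisation; the asymmetric step is of a well-established type; and O5 emerges free where a galloyl group is wanted. In step count and stereochemical security it is at least equal to the chosen plan and probably better.
- Weak points: the phenoxide can also attack the nearer epoxide carbon, giving a five-membered ring. Under basic conditions this is a real competitor, while acid activation, which favours the benzylic carbon, risks ionisation and loss of the trans relationship. The product has O5 and O3 both free, so the later galloylation must distinguish a phenol from a secondary alcohol or spend extra steps.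
- Comparison: the chosen plan sets against this a ring closure whose ring size is fixed by the tether, and a protecting-group pattern in which O3 never competes with O5. It pays with two statistical protections and a less certain asymmetric step.

Key step: step 11

Assumption: monoisopinocampheylborane made from (+)-α-pinene is taken to attack flav-2-ene 15 on the same face as it attacks 1-arylcycloalkenes, which leads to the (2R,3S) series; the reagent from (−)-α-pinene would be used if the sense proved opposite.

Remark: methyl 3,4-dihydroxybenzoate (the methyl ester of 3,4-dihydroxybenzoic acid) and 3,4,5-tris(benzyloxy)benzoic acid (perbenzylated gallic acid) are bought.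

## Route

Step 1
Reactants: 1 methyl 3,4-dihydroxybenzoate
Product: 2 methyl 3-hydroxy-4-(methoxymethoxy)benzoate
Conditions: MOMCl (1.05 equiv), K2CO3 (1.1 equiv), acetone, 0 °C → rt
Reagents that add atoms: chloromethyl methyl ether, COCCl
Why: Williamson-type O-alkylation; the 4-OH is conjugated with the ester and is the more acidic phenol, so with one equivalent of weak base its phenoxide forms and is alkylated preferentially.

Step 2
Reactants: 2 methyl 3-hydroxy-4-(methoxymethoxy)benzoate
Product: 3 methyl 3-(benzyloxy)-4-(methoxymethoxy)benzoate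
Conditions: BnBr (1.2 equiv), K2CO3 (1.5 equiv), DMF, rt → 50 °C
Reagents that add atoms: benzyl bromide, BrCc1ccccc1
Why: Williamson benzylation of the remaining phenol; the MOM ether and the methyl ester are inert to carbonate.

Step 3
Reactants: 3 methyl 3-(benzyloxy)-4-(methoxymethoxy)benzoate
Product: 4 3-(benzyloxy)-4-(methoxymethoxy)benzoic acid
Conditions: LiOH·H2O (3 equiv), THF/MeOH/H2O, 40 °C; then 1 M HCl to pH 4, 0 °C
Reagents that add atoms: lithium hydroxide, [Li+].[OH-] (its oxygen becomes the carboxyl OH)
Why: Ester saponification; MOM and benzyl ethers are stable to base, and cold, brief acidification to pH 4 should spare the MOM acetal.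

Step 4
Reactants: 5 phloroglucinol (benzene-1,3,5-triol)
Product: 6 5-(benzyloxy)benzene-1,3-diol
Conditions: 5 (3 equiv), BnBr (1 equiv), K2CO3 (1 equiv), DMF, 0 °C → rt
Reagents that add atoms: benzyl bromide, BrCc1ccccc1
Why: Williamson mono-O-benzylation of a threefold-symmetric triphenol; the outcome is statistical, so the cheap triol is used in excess (washed out with water) to keep di- and tribenzylation low, and the polar aprotic solvent favours O- over C-alkylation.

Step 5
Reactants: 6 5-(benzyloxy)benzene-1,3-diol
Product: 7 1-(benzyloxy)-3,5-bis(methoxymethoxy)benzene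
Conditions: MOMCl (2.5 equiv), iPr2NEt (3 equiv), CH2Cl2, 0 °C → rt
Reagents that add atoms: chloromethyl methyl ether, COCCl
Why: Standard MOM protection of both phenols; it also installs the two directing groups for the next step.

Step 6
Reactants: 7 1-(benzyloxy)-3,5-bis(methoxymethoxy)benzene
Product: 9 2-allyl-5-(benzyloxy)-1,3-bis(methoxymethoxy)benzene, via [4-(benzyloxy)-2,6-bis(methoxymethoxy)phenyl]lithium 8 (not isolated)
Conditions: n-BuLi (1.1 equiv), THF, 0 °C, 1 h; then CuI (10 mol %), allyl bromide (1.5 equiv), −78 °C → rt
Reagents that add atoms: allyl bromide, C=CCBr; n-butyllithium, [Li]CCCC (lithium, present in 8 only)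
Why: Directed ortho-metalation; the carbon flanked by two chelating MOM ethers is lithiated in preference to the positions next to the weaker benzyloxy director, and the aryllithium is allylated under copper catalysis.

Step 7
Reactants: 9 2-allyl-5-(benzyloxy)-1,3-bis(methoxymethoxy)benzene
Product: 10 2-allyl-5-(benzyloxy)benzene-1,3-diol
Conditions: 3 M HCl/MeOH (1:10), 40 °C
Reagents that add atoms: none
Why: Acid-catalysed acetal exchange with methanol removes both MOM groups; the large excess of methanol traps the methoxymethyl cation, and the benzyl ether and the allyl group are inert to dilute acid at this temperature.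

Step 8
Reactants: 10 2-allyl-5-(benzyloxy)benzene-1,3-diol; 4 3-(benzyloxy)-4-(methoxymethoxy)benzoic acid
Product: 11 2-allyl-5-(benzyloxy)-3-hydroxyphenyl 3-(benzyloxy)-4-(methoxymethoxy)benzoate
Conditions: 10 (3 equiv), 4 (1 equiv), DCC (1.1 equiv), DMAP (0.1 equiv), CH2Cl2, 0 °C → rt; unreacted 10 recovered
Reagents that add atoms: none
Why: Steglich esterification of a phenol; the two hydroxyls of 10 are equivalent, so either gives the same mono-ester, and an excess of recoverable diphenol keeps double acylation low.

Step 9
Reactants: 11 2-allyl-5-(benzyloxy)-3-hydroxyphenyl 3-(benzyloxy)-4-(methoxymethoxy)benzoate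
Product: 12 2-allyl-5-(benzyloxy)-3-(methoxymethoxy)phenyl 3-(benzyloxy)-4-(methoxymethoxy)benzoate
Conditions: MOMCl (1.5 equiv), iPr2NEt (2 equiv), CH2Cl2, 0 °C → rt
Reagents that add atoms: chloromethyl methyl ether, COCCl
Why: MOM protection of the remaining phenol (the future O5); the aryl ester is stable to a hindered amine base at room temperature.

Step 10
Reactants: 12 2-allyl-5-(benzyloxy)-3-(methoxymethoxy)phenyl 3-(benzyloxy)-4-(methoxymethoxy)benzoate
Product: 14 5-(benzyloxy)-3-(methoxymethoxy)-2-(2-oxoethyl)phenyl 3-(benzyloxy)-4-(methoxymethoxy)benzoate, via 2-(2,3-dihydroxypropyl)aryl benzoate 13 (not isolated)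
Conditions: OsO4 (2 mol %), NaIO4 (4 equiv), 2,6-lutidine (2 equiv), 1,4-dioxane/H2O 3:1, rt; crude aldehyde used at once
Reagents that add atoms: osmium tetroxide, O=[Os](=O)(=O)=O (delivers the oxygens of diol 13); sodium periodate, [Na+].[O-]I(=O)(=O)=O (reoxidises osmium and is the ultimate oxygen source)
Why: Lemieux–Johnson oxidative cleavage (dihydroxylation, then periodate glycol cleavage) of the terminal alkene; it is preferred to ozonolysis because the electron-rich rings tolerate it, and the lutidine buffer protects the aryl ester and the aldehyde.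

Step 11
Reactants: 14 5-(benzyloxy)-3-(methoxymethoxy)-2-(2-oxoethyl)phenyl 3-(benzyloxy)-4-(methoxymethoxy)benzoate
Product: 15 7-(benzyloxy)-2-[3-(benzyloxy)-4-(methoxymethoxy)phenyl]-5-(methoxymethoxy)-4H-chromene (the flav-2-ene)
Conditions: TiCl3 (10 equiv), Zn dust (20 equiv), DME, reflux, 2 h; then 14 in DME added by syringe pump over 10 h (final about 0.005 M), reflux; cooled, filtered through basic alumina, aq. K2CO3 wash; chromatography on Et3N-treated silica
Reagents that add atoms: none
Why: Zinc reduces TiCl3 to low-valent titanium, which transfers an electron to the aldehyde of 14, the more easily reduced carbonyl, to give a titanium-bound ketyl at the future C3. The ketyl carbon adds to the carbonyl carbon of the neighbouring aryl benzoate (the future C2), and the titanium-bound diolate gives up both oxygens to the oxophilic metal, leaving the C2=C3 enol ether while the ester oxygen stays as O1. The closest known reaction type is the intramolecular oxo-ester McMurry-type coupling that turns ortho-acyloxy aryl carbonyl compounds into benzofurans and the homologous chromenes. Ring C closes by C–C bond formation between two carbonyl carbons, a 6-exo attack of the ketyl on the ester C=O, and the tether O1–C8a–C4a–C4 allows no other ring size. No stereocentre is formed. The step needs cross-coupling of the aldehyde with an ester, which on its own is inert to the reagent, in preference to pinacol-type dimerisation or simple reduction of the aldehyde; the ortho placement of the two side chains on ring A, slow addition to an excess of pre-formed reagent and high dilution are meant to secure this. 14 contains only one ester, and benzyl and MOM ethers are spectators. The enol ether is acid-labile, hence the basic work-up and prompt use.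

Step 12
Reactants: 15 7-(benzyloxy)-2-[3-(benzyloxy)-4-(methoxymethoxy)phenyl]-5-(methoxymethoxy)-4H-chromene
Product: 17 (2R,3S)-7-(benzyloxy)-2-[3-(benzyloxy)-4-(methoxymethoxy)phenyl]-5-(methoxymethoxy)chroman-3-ol, via chroman-3-yl(isopinocampheyl)borane 16 (not isolated)
Conditions: IpcBH2 [from (+)-α-pinene, liberated beforehand from its TMEDA adduct with BF3·OEt2 and filtered] (1.5 equiv), THF, −25 °C → 0 °C; then 3 M NaOH, 30 % H2O2, 0 °C → rt
Reagents that add atoms: hydrogen peroxide, OO (oxygen of the 3-OH); monoisopinocampheylborane, C[C@H]1[C@H](B)C[C@@H]2C[C@H]1C2(C)C (boron and the isopinocampheyl group, present in 16 only)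
Why: Asymmetric hydroboration–oxidation of a trisubstituted aryl alkene: boron adds to C3 (β to O1, as in enol ether hydroborations) and hydrogen to C2 from the same face, so ring B and boron are trans, and oxidation with retention gives the 2,3-trans alcohol. The face, and with it the absolute configuration at both C2 and C3, is chosen by the isopinocampheyl group (reagent control), by analogy with 1-arylcycloalkenes.

Step 13
Reactants: 17 (2R,3S)-7-(benzyloxy)-2-[3-(benzyloxy)-4-(methoxymethoxy)phenyl]-5-(methoxymethoxy)chroman-3-ol
Product: 18 (2R,3S)-3,7-bis(benzyloxy)-2-[3-(benzyloxy)-4-(methoxymethoxy)phenyl]-5-(methoxymethoxy)chroman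
Conditions: NaH (1.3 equiv), BnBr (1.2 equiv), n-Bu4NI (5 mol %), DMF, 0 °C → rt
Reagents that add atoms: benzyl bromide, BrCc1ccccc1
Why: Williamson etherification of the secondary alkoxide; it masks O3 so that only the two phenols can be acylated later, and neither stereocentre carries an acidic hydrogen.

Step 14
Reactants: 18 (2R,3S)-3,7-bis(benzyloxy)-2-[3-(benzyloxy)-4-(methoxymethoxy)phenyl]-5-(methoxymethoxy)chroman
Product: 19 (2R,3S)-3,7-bis(benzyloxy)-2-[3-(benzyloxy)-4-hydroxyphenyl]chroman-5-ol
Conditions: conc. HCl (cat.), MeOH/THF 2:1, 45 °C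
Reagents that add atoms: none
Why: Acid-catalysed methanolysis of the two aryl MOM ethers frees exactly O5 and O4'; benzyl ethers are stable, and the mild acidity is chosen to avoid opening of the C2–O1 bond.

Step 15
Reactants: 19 (2R,3S)-3,7-bis(benzyloxy)-2-[3-(benzyloxy)-4-hydroxyphenyl]chroman-5-ol; 20 3,4,5-tris(benzyloxy)benzoic acid
Product: 21 (2R,3S)-3,7,3'-tri-O-benzylcatechin 5,4'-bis[3,4,5-tris(benzyloxy)benzoate]
Conditions: 20 (2.4 equiv), DCC (2.6 equiv), DMAP (0.4 equiv), CH2Cl2, 0 °C → rt
Reagents that add atoms: none
Why: Double Steglich esterification of the only two free hydroxyls, both phenols; the conditions are non-basic enough to leave the stereocentres and the new aryl esters untouched.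

Step 16
Reactants: 21 (2R,3S)-3,7,3'-tri-O-benzylcatechin 5,4'-bis[3,4,5-tris(benzyloxy)benzoate]
Product: 22 catechin 5,4'-di-O-gallate
Conditions: H2 (1 atm), Pd(OH)2/C (20 wt %), THF/EtOAc 1:1, rt; filtration and isolation under argon
Reagents that add atoms: none
Why: Catalytic hydrogenolysis removes all nine benzyl ethers under neutral conditions; an aprotic, non-nucleophilic solvent avoids transesterification of the aryl gallates and migration of the O4' galloyl group to the freed O3', and the stereocentres are not touched.

## Compound list

1 | methyl 3,4-dihydroxybenzoate | COC(=O)c1ccc(O)c(O)c1 | starting material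
2 | methyl 3-hydroxy-4-(methoxymethoxy)benzoate | COC(=O)c1ccc(OCOC)c(O)c1 | intermediate
3 | methyl 3-(benzyloxy)-4-(methoxymethoxy)benzoate | COC(=O)c1ccc(OCOC)c(OCc2ccccc2)c1 | intermediate
4 | 3-(benzyloxy)-4-(methoxymethoxy)benzoic acid | OC(=O)c1ccc(OCOC)c(OCc2ccccc2)c1 | intermediate
5 | phloroglucinol | Oc1cc(O)cc(O)c1 | starting material
6 | 5-(benzyloxy)benzene-1,3-diol | Oc1cc(O)cc(OCc2ccccc2)c1 | intermediate
7 | 1-(benzyloxy)-3,5-bis(methoxymethoxy)benzene | COCOc1cc(OCOC)cc(OCc2ccccc2)c1 | intermediate
8 | [4-(benzyloxy)-2,6-bis(methoxymethoxy)phenyl]lithium | [Li]c1c(OCOC)cc(OCc2ccccc2)cc1OCOC | intermediate (not isolated)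
9 | 2-allyl-5-(benzyloxy)-1,3-bis(methoxymethoxy)benzene | C=CCc1c(OCOC)cc(OCc2ccccc2)cc1OCOC | intermediate
10 | 2-allyl-5-(benzyloxy)benzene-1,3-diol | C=CCc1c(O)cc(OCc2ccccc2)cc1O | intermediate
11 | 2-allyl-5-(benzyloxy)-3-hydroxyphenyl 3-(benzyloxy)-4-(methoxymethoxy)benzoate | C=CCc1c(O)cc(OCc2ccccc2)cc1OC(=O)c1ccc(OCOC)c(OCc2ccccc2)c1 | intermediate
12 | 2-allyl-5-(benzyloxy)-3-(methoxymethoxy)phenyl 3-(benzyloxy)-4-(methoxymethoxy)benzoate | C=CCc1c(OCOC)cc(OCc2ccccc2)cc1OC(=O)c1ccc(OCOC)c(OCc2ccccc2)c1 | intermediate
13 | 5-(benzyloxy)-2-(2,3-dihydroxypropyl)-3-(methoxymethoxy)phenyl 3-(benzyloxy)-4-(methoxymethoxy)benzoate (racemic at the carbinol carbon) | OCC(O)Cc1c(OCOC)cc(OCc2ccccc2)cc1OC(=O)c1ccc(OCOC)c(OCc2ccccc2)c1 | intermediate (not isolated)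
14 | 5-(benzyloxy)-3-(methoxymethoxy)-2-(2-oxoethyl)phenyl 3-(benzyloxy)-4-(methoxymethoxy)benzoate | O=CCc1c(OCOC)cc(OCc2ccccc2)cc1OC(=O)c1ccc(OCOC)c(OCc2ccccc2)c1 | intermediate
15 | 7-(benzyloxy)-2-[3-(benzyloxy)-4-(methoxymethoxy)phenyl]-5-(methoxymethoxy)-4H-chromene | COCOc1ccc(cc1OCc1ccccc1)C1=CCc2c(OCOC)cc(OCc3ccccc3)cc2O1 | intermediate
16 | {7-(benzyloxy)-2-[3-(benzyloxy)-4-(methoxymethoxy)phenyl]-5-(methoxymethoxy)chroman-3-yl}(isopinocampheyl)borane, boron trans to ring B, same spatial arrangement at C2 and C3 as in 17 | COCOc1ccc([C@H]2Oc3cc(OCc4ccccc4)cc(OCOC)c3C[C@@H]2B[C@@H]2C[C@@H]3C[C@H]([C@H]2C)C3(C)C)cc1OCc1ccccc1 | intermediate (not isolated)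
17 | (2R,3S)-7-(benzyloxy)-2-[3-(benzyloxy)-4-(methoxymethoxy)phenyl]-5-(methoxymethoxy)chroman-3-ol | COCOc1ccc([C@H]2Oc3cc(OCc4ccccc4)cc(OCOC)c3C[C@@H]2O)cc1OCc1ccccc1 | intermediate
18 | (2R,3S)-3,7-bis(benzyloxy)-2-[3-(benzyloxy)-4-(methoxymethoxy)phenyl]-5-(methoxymethoxy)chroman | COCOc1ccc([C@H]2Oc3cc(OCc4ccccc4)cc(OCOC)c3C[C@@H]2OCc2ccccc2)cc1OCc1ccccc1 | intermediate
19 | (2R,3S)-3,7-bis(benzyloxy)-2-[3-(benzyloxy)-4-hydroxyphenyl]chroman-5-ol | Oc1ccc([C@H]2Oc3cc(OCc4ccccc4)cc(O)c3C[C@@H]2OCc2ccccc2)cc1OCc1ccccc1 | intermediate
20 | 3,4,5-tris(benzyloxy)benzoic acid | OC(=O)c1cc(OCc2ccccc2)c(OCc2ccccc2)c(OCc2ccccc2)c1 | starting material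
21 | (2R,3S)-3,7,3'-tri-O-benzylcatechin 5,4'-bis[3,4,5-tris(benzyloxy)benzoate] | O=C(Oc1ccc([C@H]2Oc3cc(OCc4ccccc4)cc(OC(=O)c4cc(OCc5ccccc5)c(OCc5ccccc5)c(OCc5ccccc5)c4)c3C[C@@H]2OCc2ccccc2)cc1OCc1ccccc1)c1cc(OCc2ccccc2)c(OCc2ccccc2)c(OCc2ccccc2)c1 | intermediate
22 | catechin 5,4'-di-O-gallate, (2R,3S) | O=C(Oc1ccc([C@H]2Oc3cc(O)cc(OC(=O)c4cc(O)c(O)c(O)c4)c3C[C@@H]2O)cc1O)c1cc(O)c(O)c(O)c1 | target

## Step count and least certain steps

Total: 16 steps. Longest linear sequence: 13 steps (steps 4–16, from phloroglucinol 5). The ring-B acid 4 takes three steps (1–3) and joins at step 8; acid 20 joins at step 15.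

**Step 11 (key step).** The most likely failures are intermolecular pinacol-type dimerisation or plain reduction of the enolisable arylacetaldehyde before it finds the ester, loss of MOM groups to the Lewis-acidic titanium and zinc chlorides at reflux, and hydrolysis of the enol ether during isolation. The fallback sets out from 12 and comes back at 15. The ester carbonyl of 12 is methylenated with the Tebbe reagent Cp2Ti(μ-Cl)(μ-CH2)AlMe2 (THF, pyridine, −40 °C → rt), a reaction well known for aryl benzoates, to give 2-allyl-5-(benzyloxy)-3-(methoxymethoxy)phenyl 1-[3-(benzyloxy)-4-(methoxymethoxy)phenyl]vinyl ether F1. Ring-closing olefin metathesis of F1 with second-generation Grubbs catalyst (toluene, 70 °C) then forms the same C2=C3 bond from the same ester carbon with loss of ethene, giving 15 without passing through the aldehyde.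

**Step 12.** The most likely failure is insufficient facial discrimination, or even the opposite sense, because the substrate is an enol ether with O1 in place of a ring CH2 of the carbocyclic models. The hindered borane may also react slowly, allowing the acid-labile enol ether to decompose. The fallback sets out from 15 and comes back at 17. Hydroboration–oxidation with BH3·SMe2 (THF, 0 °C; NaOH, H2O2) gives racemic trans-7-(benzyloxy)-2-[3-(benzyloxy)-4-(methoxymethoxy)phenyl]-5-(methoxymethoxy)chroman-3-ol F2. Steglich esterification with (S)-2-methoxy-2-phenylacetic acid gives two diastereomeric esters, which are separated by chromatography or crystallisation. The (2R,3S)-chroman-3-yl (S)-2-methoxy-2-phenylacetate F3 is then methanolysed (K2CO3, MeOH) to return enantiopure 17. This resolution gives up half the material but secures the configuration.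

**Step 8.** The most likely failure is over-acylation to the diester, with loss of acid 4, and tedious separation of a statistical mixture. The fallback sets out from 10 and comes back at 15; it removes the statistical event by keeping the symmetry through the key step.
- Diphenol 10 is esterified on both oxygens with 4 (2.4 equiv, DCC, DMAP) to give 2-allyl-5-(benzyloxy)-1,3-phenylene bis[3-(benzyloxy)-4-(methoxymethoxy)benzoate] F4.
- Lemieux–Johnson cleavage gives 5-(benzyloxy)-2-(2-oxoethyl)-1,3-phenylene bis[3-(benzyloxy)-4-(methoxymethoxy)benzoate] F5.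
- The titanium coupling of step 11, in which either of the two equivalent esters may react, gives 7-(benzyloxy)-2-[3-(benzyloxy)-4-(methoxymethoxy)phenyl]-4H-chromen-5-yl 3-(benzyloxy)-4-(methoxymethoxy)benzoate F6.
- Methanolysis (K2CO3, MeOH) removes the spectator ester, returning it as methyl ester 3, and gives 7-(benzyloxy)-2-[3-(benzyloxy)-4-(methoxymethoxy)phenyl]-4H-chromen-5-ol F7.
- MOM protection (MOMCl, iPr2NEt) converts F7 into 15.

**Step 16.** The most likely failure is slow cleavage of the secondary O3 benzyl ether, which forces long exposure. During this time the O4' galloyl group may migrate to the freed O3', or the benzylic C2–O1 bond may be hydrogenolysed. The fallback sets out from 17 and comes back at 22; it leaves O3 unprotected so that only fast-cleaving aryl benzyl ethers remain at the end.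
- Acid methanolysis of the MOM groups of 17 gives (2R,3S)-7-(benzyloxy)-2-[3-(benzyloxy)-4-hydroxyphenyl]chroman-3,5-diol F8.
- Acid 20 is converted with oxalyl chloride into 3,4,5-tris(benzyloxy)benzoyl chloride F9.
- F8 is acylated with F9 and Et3N without DMAP at −20 °C, conditions under which phenoxides react far faster than the hindered secondary alcohol, to give (2R,3S)-7,3'-di-O-benzylcatechin 5,4'-bis[3,4,5-tris(benzyloxy)benzoate] F10.
- Brief hydrogenolysis of F10 (H2, Pd(OH)2/C, THF/EtOAc) gives 22.

## Further compounds

F1 | step 11 | 2-allyl-5-(benzyloxy)-3-(methoxymethoxy)phenyl 1-[3-(benzyloxy)-4-(methoxymethoxy)phenyl]vinyl ether | C=CCc1c(OCOC)cc(OCc2ccccc2)cc1OC(=C)c1ccc(OCOC)c(OCc2ccccc2)c1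
F2 | step 12 | racemic trans-7-(benzyloxy)-2-[3-(benzyloxy)-4-(methoxymethoxy)phenyl]-5-(methoxymethoxy)chroman-3-ol (1:1 mixture of the 2R,3S and 2S,3R enantiomers) | COCOc1ccc([C@H]2Oc3cc(OCc4ccccc4)cc(OCOC)c3C[C@@H]2O)cc1OCc1ccccc1.COCOc1ccc([C@@H]2Oc3cc(OCc4ccccc4)cc(OCOC)c3C[C@H]2O)cc1OCc1ccccc1
F3 | step 12 | (2R,3S)-7-(benzyloxy)-2-[3-(benzyloxy)-4-(methoxymethoxy)phenyl]-5-(methoxymethoxy)chroman-3-yl (S)-2-methoxy-2-phenylacetate | COCOc1ccc([C@H]2Oc3cc(OCc4ccccc4)cc(OCOC)c3C[C@@H]2OC(=O)[C@@H](OC)c2ccccc2)cc1OCc1ccccc1
F4 | step 8 | 2-allyl-5-(benzyloxy)-1,3-phenylene bis[3-(benzyloxy)-4-(methoxymethoxy)benzoate] | C=CCc1c(OC(=O)c2ccc(OCOC)c(OCc3ccccc3)c2)cc(OCc2ccccc2)cc1OC(=O)c1ccc(OCOC)c(OCc2ccccc2)c1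
F5 | step 8 | 5-(benzyloxy)-2-(2-oxoethyl)-1,3-phenylene bis[3-(benzyloxy)-4-(methoxymethoxy)benzoate] | O=CCc1c(OC(=O)c2ccc(OCOC)c(OCc3ccccc3)c2)cc(OCc2ccccc2)cc1OC(=O)c1ccc(OCOC)c(OCc2ccccc2)c1
F6 | step 8 | 7-(benzyloxy)-2-[3-(benzyloxy)-4-(methoxymethoxy)phenyl]-4H-chromen-5-yl 3-(benzyloxy)-4-(methoxymethoxy)benzoate | COCOc1ccc(cc1OCc1ccccc1)C1=CCc2c(OC(=O)c3ccc(OCOC)c(OCc4ccccc4)c3)cc(OCc3ccccc3)cc2O1
F7 | step 8 | 7-(benzyloxy)-2-[3-(benzyloxy)-4-(methoxymethoxy)phenyl]-4H-chromen-5-ol | COCOc1ccc(cc1OCc1ccccc1)C1=CCc2c(O)cc(OCc3ccccc3)cc2O1
F8 | step 16 | (2R,3S)-7-(benzyloxy)-2-[3-(benzyloxy)-4-hydroxyphenyl]chroman-3,5-diol | Oc1ccc([C@H]2Oc3cc(OCc4ccccc4)cc(O)c3C[C@@H]2O)cc1OCc1ccccc1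
F9 | step 16 | 3,4,5-tris(benzyloxy)benzoyl chloride | O=C(Cl)c1cc(OCc2ccccc2)c(OCc2ccccc2)c(OCc2ccccc2)c1
F10 | step 16 | (2R,3S)-7,3'-di-O-benzylcatechin 5,4'-bis[3,4,5-tris(benzyloxy)benzoate] (free 3-OH) | O=C(Oc1ccc([C@H]2Oc3cc(OCc4ccccc4)cc(OC(=O)c4cc(OCc5ccccc5)c(OCc5ccccc5)c(OCc5ccccc5)c4)c3C[C@@H]2O)cc1OCc1ccccc1)c1cc(OCc2ccccc2)c(OCc2ccccc2)c(OCc2ccccc2)c1
A1 | alternative 1 | 5-(benzyloxy)-2-{[(4S,5S)-5-[3-(benzyloxy)-4-(methoxymethoxy)phenyl]-2,2-dimethyl-1,3-dioxolan-4-yl]methyl}-3-(triisopropylsilyloxy)phenol | COCOc1ccc(cc1OCc1ccccc1)[C@@H]1OC(C)(C)O[C@H]1Cc1c(O)cc(OCc2ccccc2)cc1O[Si](C(C)C)(C(C)C)C(C)C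
A2 | alternative 1 | 3-(benzyloxy)-1-diazobut-3-en-2-one | C=C(OCc1ccccc1)C(=O)C=[N+]=[N-]
A3 | alternative 1 | 3-(benzyloxy)buta-1,3-dien-1-one (vinylketene) | C=C(OCc1ccccc1)C=C=O
A4 | alternative 1 | (4S,5S)-4-[3-(benzyloxy)-4-(methoxymethoxy)phenyl]-2,2-dimethyl-5-[3-(triisopropylsilyloxy)prop-2-yn-1-yl]-1,3-dioxolane | COCOc1ccc(cc1OCc1ccccc1)[C@@H]1OC(C)(C)O[C@H]1CC#CO[Si](C(C)C)(C(C)C)C(C)C
A5 | alternative 2 | (2R,3R)-3,7,3'-tri-O-benzyl-5,4'-di-O-methoxymethyltaxifolin | COCOc1ccc(cc1OCc1ccccc1)[C@H]1Oc2cc(OCc3ccccc3)cc(OCOC)c2C(=O)[C@@H]1OCc1ccccc1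
A6 | alternative 2 | 5-(benzyloxy)-3-(methoxymethoxy)-2-(trimethylsilyl)phenyl trifluoromethanesulfonate | C[Si](C)(C)c1c(OCOC)cc(OCc2ccccc2)cc1OS(=O)(=O)C(F)(F)F
A7 | alternative 2 | 5-(benzyloxy)-3-(methoxymethoxy)benzyne | COCOC1=CC(OCc2ccccc2)=CC#C1
A8 | alternative 2 | methyl (2R,3R)-2-(benzyloxy)-3-[3-(benzyloxy)-4-(methoxymethoxy)phenyl]-3-hydroxypropanoate (anti) | COCOc1ccc(cc1OCc1ccccc1)[C@@H](O)[C@@H](OCc1ccccc1)C(=O)OC
A9 | alternative 3 | (2R,3S)-7,3'-di-O-benzyl-4'-O-methoxymethylcatechin | COCOc1ccc(cc1OCc1ccccc1)[C@H]1Oc2cc(OCc3ccccc3)cc(O)c2C[C@@H]1O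
A10 | alternative 3 | 5-(benzyloxy)-2-{[(2S,3S)-3-[3-(benzyloxy)-4-(methoxymethoxy)phenyl]oxiran-2-yl]methyl}-1,3-phenylene bis(tert-butyldimethylsilyl) ether | COCOc1ccc(cc1OCc1ccccc1)[C@@H]1O[C@H]1Cc1c(O[Si](C)(C)C(C)(C)C)cc(OCc2ccccc2)cc1O[Si](C)(C)C(C)(C)C
A11 | alternative 3 | (E)-1-[3-(benzyloxy)-4-(methoxymethoxy)phenyl]-3-[4-(benzyloxy)-2,6-bis(tert-butyldimethylsilyloxy)phenyl]prop-1-ene | COCOc1ccc(cc1OCc1ccccc1)/C=C/Cc1c(O[Si](C)(C)C(C)(C)C)cc(OCc2ccccc2)cc1O[Si](C)(C)C(C)(C)C
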